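## Structural features

The target is a germacranolide whose ten-membered carbocycle C1–C10 is bridged by an ether oxygen between C5 and C10, so that two oxepanes share O, C5 and C10 (an 11-oxabicyclo[4.4.1]undecane). An α-methylene-γ-lactone (C11–C13, closed on O8) is trans-fused to the lactone-side oxepane at C7–C8, and an isovalerate sits on C9. Of the six stereocentres, C4 and C5 are neighbours in the carbocycle-side oxepane, while C7, C8, C9 and the fully substituted ether carbon C10 form a contiguous row in the other; C5 and C10 are the bridgeheads. Around the lactone-side oxepane H7/H8 and H8/H9 are trans, O9 is cis to the C10 methyl, and C4 and C1 lie on the same face across the ether oxygen, which is the all-equatorial pattern of a 2,7-cis-disubstituted oxepane. Fragile groups are the exocyclic methylene lactone (Michael acceptor, reducible, must appear last), the two acyl groups on the vicinal oxygens O8 and O9 (acyl migration) and, in intermediates, every centre α to a carbonyl (C4, C8, C11). The real difficulty is the oxygen-bridged pair of seven-membered rings with a quaternary ether carbon beside four contiguous stereocentres and no functional group in the C1–C4 bridge. The key step exploits that C5 carries the ring oxygen and C8 lies α to C9: with C9 as a ketone, C5–C8 is a retro-aldol bond, so the lactone-side oxepane (O, C5, C6, C7, C8, C9, C10) is a 3(2H)-furanone (O, C5, C8, C9, C10) into whose C5=C8 bond the carbons C6 and C7 of a butenoate hung on O8 are inserted.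

## Logic of the disconnections

34 ⇒ 32 (forward through 33). No skeletal bond is cut; the C11=C13 double bond is traced back to a C13 hydroxyl. The conjugated methylene cannot coexist with hydride, low-valent metal or hydrogenation steps, so it is unveiled last. The gain is a saturated lactone that tolerates the earlier steps. The demand is that O13 stays masked until the last reduction; the primary leaving group makes the elimination exocyclic.

32 ⇒ 31 ⇒ 30. The C2–C3 bond is cut (forward: reductive coupling of two aldehydes to C2=C3, then hydrogenation that also frees O13). C2 and C3 are the only unfunctionalised neighbours in the bridge and lie farthest from all stereocentres. The gain is that the bridged bicycle becomes a monocyclic oxepane with two short arms. The demand is that the arms on C5 and C10 are cis across the ring oxygen and that 30 survives without epimerisation at C4 or β-elimination.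

30 ⇒ 29 ⇒ 28 ⇒ 26 + 27 ⇒ 25. Only functional groups change: aldehydes back to silyl ethers, the C9–O acyl bond cut, the C9 alcohol taken back to the ketone. The ketone is what the next retrosynthetic step needs, and it makes C8 correctable. The gain is that C8 and C9 need no earlier control. The demand is hydride delivery to C9 from the face of the C10 side chain without migration of the lactone acyl group.

25 ⇒ 23 (forward through 24). The C5–C8 bond is re-formed and H5 removed, contracting the oxepanone to a tetrahydrofuranone fused to a cyclobutane. C5 (ether donor) and C8 (α to the ketone) stand in a retro-aldol relationship, so the forward cleavage is driven by strain. The gain is that a seven-membered ring is exchanged for five- and four-membered rings that a cycloaddition can make. The demand is selective heterolysis of this one bond, hydride capture at C5 anti to the C10 chain, and thermodynamic control at C8.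

23 ⇒ 22. C7–C8 and C5–C6 are cut (the key step). Both bonds come from a flat enone and an alkene held by the future lactone as tether. The gain is that every ring stereocentre except C10 disappears. The demand is addition to the furanone face that carries the C10 chain, which only C11 can enforce, and straight rather than crossed regiochemistry. The configurations of 22 and 23 were checked against 34: 10R and 4S carry over unchanged, 7R requires the cyclobutane on the face of the C10 chain (5R,8S), and 11S places the benzyloxymethyl group exo. No correction of constitution or descriptors was needed.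

22 ⇒ 13 + 20 (forward through 21). The ester bond O8–C12 is cut, which makes the route convergent. The demand is acylation without base-induced epimerisation or conjugation at C11, which is both allylic and α to an activated ester; this is where the precursor design is tightened (base-free acid chloride formation, stoichiometric enolate, no amine).

13 ⇒ 11 (forward through 12) ⇒ 6 + 10. In 13 the O–C5 and C8–C9 bonds are cut and the C8 oxygen is reattached to C9 as an ester; the C8–O bond of 11 is then cut. This places the C8 oxygen without any oxidation step and joins the halves by a simple carboxylate alkylation. The gain is two small chiral-pool pieces. The demand is enolisation at C8 only, with C4 untouched.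

6 ⇒ 5 ⇒ 2 + 4; 2 ⇒ 1; 4 ⇒ 3. The C10–C1 bond is cut. C10 is taken from lactic acid by alkylation with retention through its acetal, and the two-carbon arm arrives already silylated. The demand is an electrophile that reacts at −78 °C.

10 ⇒ 9 ⇒ 8 ⇒ 7. The C5–C8 bond is cut (one-carbon homologation of an acyl group). C4 comes from the hydroxy ester 7, so no reaction has to create it.

20 ⇒ 18 (forward through 19) ⇒ 17 ⇒ 14 + 15 (forward through 16). The C11–C13 bond is cut. The auxiliary sets C11, and the demand is α-attack on the dienolate and a cleavage that does not epimerise.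

## Other disconnections considered

Alternative 1: The cut is C6–C7, with the C11=C13 bond traced back to an allylic sulfone. In the forward sense the primary C6 radical from iodide A1 would add 7-exo to C7 of the enoate and the adduct radical would expel the ethylsulfonyl radical, giving methylene ester A2; loss of SO2 leaves an ethyl radical that carries the chain by iodine abstraction.
- In its favour: addition–fragmentation on allyl sulfones is established, and on precedent this alternative is better than the chosen plan. No tin hydride is needed. The methylene appears in the ring-forming step, which equals or betters the chosen end game.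
- Against it here: a 7-exo closure of a primary radical is slow and would compete with 1,5-hydrogen transfer and iodine-transfer oligomerisation. C7 would be set in a flexible seven-membered transition state with only C8 as neighbour. A1 already contains the second oxepane, the quaternary C10 and the C8/C9 diol, so the hard problems move into the precursor.
- Comparison: structurally it closes the lactone-side ring last on a preformed oxepane, the chosen plan the reverse. Mechanistically it is a thermal radical chain against a photocycloaddition followed by an ionic fragmentation. After the key step it is shorter (desilylation and lactonisation only), but the longer linear access to A1 should make the overall economy similar.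

Alternative 2: The cuts are O–C10 and C1–C10, with O–C3 reconnected. Rh2(OAc)4 would convert diazo ketone A3 into a carbenoid at C10; capture by the oxetane oxygen and a [2,3]-shift onto the vinyl terminus would open the oxetane and give bicyclic ketone A4.
- In its favour: the oxygen bridge, both seven-membered rings and the quaternary C10 would form in one catalytic step, driven by oxetane strain. In bonds and rings made per step it is better than the chosen key step.
- Against it here: C10 would arise from a planar carbenoid, so its configuration depends on which diastereomeric ylide rearranges. α-Methyl diazo ketones are prone to 1,2-hydride migration, and C–H insertion competes with seven-membered ylide formation. A4 still lacks the C9 stereocentre (reduction inside a rigid bicycle, where the open face would be expected to give the wrong epimer), the isovalerate, the saturated C2–C3 bond and the methylene group. A3 needs a stereodefined trisubstituted oxetane.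
- Comparison: structurally it builds the bridge first and decorates afterwards, while the chosen plan sets C9 on a flexible monocycle and bridges later. Mechanistically both rely on a strained intermediate, but here the strain is spent in the same step. The key step is more economical, the tail after it longer, and the stereochemical risk at C9 and C10 is higher.

Alternative 3: The cuts are C7–C8 and the lactone bond O–C12. CrCl2 would convert allylic bromide A5 into an allylchromium species that adds through C7 to the C8 aldehyde, and the chromium alkoxide would close the lactone to give A6.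
- In its favour: intramolecular allylation with 2-(bromomethyl)acrylates under divalent chromium is a standard entry to α-methylene-γ-lactones and tolerates esters and silyl ethers. In precedent and chemoselectivity it is better than the chosen plan. Only desilylation and acylation would remain, so the end game is equal or better.
- Against it here: the seven-membered closure must deliver the trans C7/C8 relationship through a ring-constrained transition state, which is not obviously favoured. The aldehyde carbon C8 is α to the oxygenated C9, which may epimerise. Chromium is used in excess. A5 already holds the carbocycle-side oxepane with C4, C5, C9 and quaternary C10, none of which the key step helps to build.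
- Comparison: structurally both plans close the lactone-side oxepane, here by one C–C bond on a finished bicyclic half, in the chosen plan by ring expansion of a furanone made from two chiral-pool acids. Mechanistically the alternative is the more conservative. In total length the two should be close; the chosen plan gains convergence and pays with two steps without direct precedent.

Key step: step 14

Remark: atoms carry germacrane numbers throughout (C1–C15; the ether oxygen joins C5 and C10).
Remark: a commercial 2-methyl-5-ethyl-4-hydroxyfuranone is not used as the furanone source, because it is a pair of ring tautomers and a later hydroxymethylation beside C5 could not control C4; C4 and C10 are both taken from the chiral pool.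
Assumption: the trans-fused lactone is taken as the more stable C8 epimer of 25, since both ring-fusion bonds are then equatorial on the oxepanone.
Assumption: C11 of 23–32 is drawn as set in step 11; it may equilibrate in step 15 and is removed in step 22, so it has no bearing on 34.

## Steps

Step 1
Reactants: 1 (S)-lactic acid
Product: 2 (2S,5S)-2-tert-butyl-5-methyl-1,3-dioxolan-4-one
Conditions: t-BuCHO, TsOH·H2O (cat.), H2SO4 (cat.), pentane, reflux (Dean–Stark); crystallisation at −78 °C
Reagents that add atoms: pivalaldehyde CC(C)(C)C=O
Why: Acid-catalysed acetalisation (self-regeneration of stereocentres); the cis acetal is the thermodynamic isomer and is purified by crystallisation, so the lactic acid configuration is stored in the acetal carbon.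

Step 2
Reactants: 3 2-(tert-butyldimethylsilyloxy)ethanol
Product: 4 2-(tert-butyldimethylsilyloxy)ethyl trifluoromethanesulfonate
Conditions: Tf2O, 2,6-lutidine, CH2Cl2, −78 °C; used at once
Reagents that add atoms: trifluoromethanesulfonic anhydride O=S(=O)(OS(=O)(=O)C(F)(F)F)C(F)(F)F
Why: O-Sulfonylation of a primary alcohol; a triflate is chosen because the hindered dioxolanone enolate is stable only at low temperature and needs an electrophile that reacts at −78 °C.

Step 3
Reactants: 2 (2S,5S)-2-tert-butyl-5-methyl-1,3-dioxolan-4-one; 4 2-(tert-butyldimethylsilyloxy)ethyl trifluoromethanesulfonate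
Product: 5 (2S,5R)-2-tert-butyl-5-[2-(tert-butyldimethylsilyloxy)ethyl]-5-methyl-1,3-dioxolan-4-one
Conditions: LDA, THF, −78 °C; then 4, −78 → −40 °C
Reagents that add atoms: none
Why: Enolate alkylation of the acetal-protected lactate; the electrophile enters trans to the tert-butyl group, which is retention at the former lactic acid carbon and sets C10 (R) with C1–C2 attached.

Step 4
Reactants: 5 (2S,5R)-2-tert-butyl-5-[2-(tert-butyldimethylsilyloxy)ethyl]-5-methyl-1,3-dioxolan-4-one
Product: 6 (R)-4-(tert-butyldimethylsilyloxy)-2-hydroxy-2-methylbutanoic acid
Conditions: LiOH, THF/H2O, 0 → 20 °C; then aq. HCl to pH 4, 0 °C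
Reagents that add atoms: lithium hydroxide [Li+].[OH-]
Why: Saponification of the acetal ester releases pivalaldehyde and the α-hydroxy acid; the quaternary centre cannot epimerise and the primary silyl ether tolerates the brief mild acidification.

Step 5
Reactants: 7 methyl (S)-3-hydroxy-2-methylpropanoate
Product: 8 methyl (S)-3-(tert-butyldimethylsilyloxy)-2-methylpropanoate
Conditions: TBSCl, imidazole, DMF, 20 °C
Reagents that add atoms: tert-butyldimethylsilyl chloride CC(C)(C)[Si](C)(C)Cl
Why: Silylation of the primary alcohol; the same silyl group as on the other arm allows both to be removed together in step 18.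

Step 6
Reactants: 8 methyl (S)-3-(tert-butyldimethylsilyloxy)-2-methylpropanoate
Product: 9 (S)-3-(tert-butyldimethylsilyloxy)-N-methoxy-N,2-dimethylpropanamide
Conditions: MeNH(OMe)·HCl, i-PrMgCl, THF, −20 °C
Reagents that add atoms: N,O-dimethylhydroxylamine hydrochloride CNOC.Cl
Why: Weinreb amide formation by aminolysis with the magnesium amide; at −20 °C the α-centre (the future C4) should not epimerise.

Step 7
Reactants: 9 (S)-3-(tert-butyldimethylsilyloxy)-N-methoxy-N,2-dimethylpropanamide
Product: 10 (S)-4-(tert-butyldimethylsilyloxy)-1-chloro-3-methylbutan-2-one
Conditions: ICH2Cl, MeLi·LiBr, THF, −78 °C; aq. NH4Cl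
Reagents that add atoms: chloroiodomethane ClCI
Why: Addition of chloromethyllithium (made in situ by iodine–lithium exchange) to a Weinreb amide; the chelated tetrahedral intermediate prevents over-addition and α-epimerisation and delivers C8 as an electrophilic CH2 next to the C5 carbonyl.

Step 8
Reactants: 6 (R)-4-(tert-butyldimethylsilyloxy)-2-hydroxy-2-methylbutanoic acid; 10 (S)-4-(tert-butyldimethylsilyloxy)-1-chloro-3-methylbutan-2-one
Product: 11 (3S)-4-(tert-butyldimethylsilyloxy)-3-methyl-2-oxobutyl (2R)-4-(tert-butyldimethylsilyloxy)-2-hydroxy-2-methylbutanoate
Conditions: Cs2CO3 (0.5 equiv), DMF, 20 °C; then 10, NaI (cat.)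
Reagents that add atoms: none
Why: SN2 O-alkylation of a caesium carboxylate by an α-chloro ketone; it makes the hindered ester without activating the acid, the preformed carboxylate is too weak a base to epimerise C4, and the ester oxygen is the future C8 oxygen.

Step 9
Reactants: 11 (3S)-4-(tert-butyldimethylsilyloxy)-3-methyl-2-oxobutyl (2R)-4-(tert-butyldimethylsilyloxy)-2-hydroxy-2-methylbutanoate
Product: 13 (2R)-2-[2-(tert-butyldimethylsilyloxy)ethyl]-5-[(2S)-1-(tert-butyldimethylsilyloxy)propan-2-yl]-4-hydroxy-2-methylfuran-3(2H)-one, via hydroxy diketone 12 (not isolated)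
Conditions: LDA (3.2 equiv), THF, −78 → −20 °C; AcOH; then PPTS, 4 Å MS, CH2Cl2, 40 °C
Reagents that add atoms: none
Why: Chan rearrangement: the ketone enolate at the doubly activated C8 attacks the ester carbonyl C9 (the acyl part has no α-hydrogen), and the 1,2-acyl shift forms C8–C9 and leaves the former ester oxygen as the C8 hydroxyl. Acid-catalysed cyclodehydration of the α′-hydroxy 1,3-diketone (C10–OH onto C5) then gives the 4-hydroxy-3(2H)-furanone, in which C8 is no longer stereogenic; C4 is not involved because enolisation takes place at C8.

Step 10
Reactants: 14 but-3-enoic acid; 15 (R)-4-benzyl-1,3-oxazolidin-2-one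
Product: 17 (R)-4-benzyl-3-(but-3-enoyl)-1,3-oxazolidin-2-one, via mixed pivalic anhydride 16 (not isolated)
Conditions: PivCl, Et3N, THF, −20 °C; then 15, LiCl, 20 °C
Reagents that add atoms: none
Why: N-Acylation of the auxiliary through the mixed anhydride; attack occurs at the less hindered butenoyl carbonyl.

Step 11
Reactants: 17 (R)-4-benzyl-3-(but-3-enoyl)-1,3-oxazolidin-2-one
Product: 18 (R)-4-benzyl-3-[(2S)-2-(benzyloxymethyl)but-3-enoyl]-1,3-oxazolidin-2-one
Conditions: TiCl4, i-Pr2NEt, CH2Cl2, 0 °C; then BnOCH2Cl, 0 °C
Reagents that add atoms: benzyl chloromethyl ether ClCOCc1ccccc1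
Why: Evans alkylation of the chelated titanium (Z)-dienolate at its α-carbon; the electrophile enters opposite the benzyl group of the (R)-auxiliary and sets C11 (S). Allylic 1,3-strain in the product disfavours deprotonation, which protects the new centre from epimerisation and conjugation.

Step 12
Reactants: 18 (R)-4-benzyl-3-[(2S)-2-(benzyloxymethyl)but-3-enoyl]-1,3-oxazolidin-2-one
Product: 20 (S)-2-(benzyloxymethyl)but-3-enoic acid, via peroxy acid 19 (not isolated)
Conditions: LiOH, H2O2, THF/H2O, 0 °C; then Na2SO3; aq. HCl to pH 3
Reagents that add atoms: hydrogen peroxide OO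
Why: Hydroperoxide cleavage of the imide at the exocyclic carbonyl; lithium hydroperoxide is nucleophilic but weakly basic, so the α-vinyl centre should survive, and sulfite reduces the peroxy acid and excess oxidant.

Step 13
Reactants: 20 (S)-2-(benzyloxymethyl)but-3-enoic acid; 13 (2R)-2-[2-(tert-butyldimethylsilyloxy)ethyl]-5-[(2S)-1-(tert-butyldimethylsilyloxy)propan-2-yl]-4-hydroxy-2-methylfuran-3(2H)-one
Product: 22 (5R)-5-[2-(tert-butyldimethylsilyloxy)ethyl]-2-[(2S)-1-(tert-butyldimethylsilyloxy)propan-2-yl]-5-methyl-4-oxo-4,5-dihydrofuran-3-yl (2S)-2-(benzyloxymethyl)but-3-enoate, via acid chloride 21 (not isolated)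
Conditions: 20, 1-chloro-N,N,2-trimethylprop-1-en-1-amine, CH2Cl2, 0 °C; separately 13, NaHMDS (1.0 equiv), THF, −78 °C; combine at −78 °C; pH 7 buffer
Reagents that add atoms: none
Why: O-Acylation of a preformed enolate by an acid chloride made under neutral conditions; the only base present is the stoichiometric, weakly basic enolate oxygen, so ketene formation and epimerisation at C11 should be suppressed, and the hard acyl chloride attacks oxygen rather than the hindered C5. The ester is used promptly.

Step 14
Reactants: 22 (5R)-5-[2-(tert-butyldimethylsilyloxy)ethyl]-2-[(2S)-1-(tert-butyldimethylsilyloxy)propan-2-yl]-5-methyl-4-oxo-4,5-dihydrofuran-3-yl (2S)-2-(benzyloxymethyl)but-3-enoate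
Product: 23 tricyclic photoadduct (4S,5R,7R,8S,10R,11S): cyclobutane C5–C6–C7–C8 cis-fused to the γ-lactone at C7–C8 and to the tetrahydrofuran-3-one at C5–C8, cyclobutane on the face of the C10 silyloxyethyl chain, benzyloxymethyl group exo (trans to C6)
Conditions: hν (350–366 nm, Pyrex), degassed CH2Cl2 (0.005 M), 20 °C
Reagents that add atoms: none
Why: Proposed new method: excitation of the furanone (n–π*, then intersystem crossing) gives a triplet enone whose C8 attacks the internal alkene carbon C7, and the resulting C5/C6 1,4-diradical closes after spin inversion; the closest known reaction types are the de Mayo reaction and the intramolecular [2+2] photocycloaddition of 3(2H)-furanones, 2-alkenyloxy enones and other vinylogous esters, and what is new is the ester tether on a 4-acyloxy-3(2H)-furanone. The γ-lactone closes 5-exo-trig (rule of five, two tether atoms between C8 and C7), which also fixes the straight rather than the crossed regiochemistry, and the cyclobutane closes by recombination of the 1,4-diradical. C7 is controlled by C11: in the five-membered transition state the benzyloxymethyl group takes the exo position trans to C6, which for 11S means addition to the furanone face that carries the C10 side chain and gives 7R. C5 and C8 follow from the obligatory cis fusion of the cyclobutane to both five-membered rings and are erased in step 15. The step needs facial selectivity against a weak opposing bias of C10, where methyl and CH2CH2OSi differ little near the ring, and it needs the ester rotamer in which C8 and C11 are cis about the O–C12 bond, which is reachable because unproductive excitation of the extended rotamer only returns starting material. C11 itself is safe in the neutral, aprotic medium.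

Step 15
Reactants: 23 tricyclic photoadduct
Product: 25 trans-lactone-fused oxepan-3-one (4S,5R,7R,8R,10R,11S): ring O–C10(CH3)(CH2CH2OTBS)–C9(=O)–C8H(O)–C7H–C6H2–C5H[CH(CH3)CH2OTBS], lactone O8–C12(=O)–C11H(CH2OBn)–C7, via silyl enol ether 24 (not isolated)
Conditions: TMSOTf (1.3 equiv), Et3SiH (5 equiv), CH2Cl2, −78 → −40 °C; then MeOH, DBU, −78 → 20 °C
Reagents that add atoms: none
Why: Proposed new method: silylation of the C9 carbonyl (pull) and the lone pair of the ring oxygen (push) should heterolyse the strained C5–C8 bond to an oxepanyl oxocarbenium ion and the C8=C9 silyl enol ether, the closest known reaction types being the de Mayo retro-aldol step, the Lewis-acid opening of donor–acceptor cyclobutanes and the Et3SiH/TMSOTf reduction of cyclic oxocarbenium ions. Et3SiH should add to C5 anti to the C10 CH2CH2OSi chain, which shields its own face and can cap the cation reversibly through its ether oxygen, so that C4 and C1 end cis across the ring oxygen (5R). Methanol then cleaves the enol ether and DBU equilibrates the α-acyloxy ketone to the trans-fused lactone (8R).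

Step 16
Reactants: 25 trans-lactone-fused oxepan-3-one
Product: 26 C9 alcohol (4S,5R,7R,8R,9S,10R,11S)
Conditions: NaBH4, MeOH/THF, −40 °C; aq. NH4Cl
Reagents that add atoms: none
Why: Hydride reduction of a ketone; in the chair-like oxepanone with the C5 and C10 chains and both lactone bonds equatorial the C10 methyl is axial, so the small hydride should enter anti to it (axial attack) and give the equatorial 9S alcohol, trans to O8 and cis to the methyl. Low temperature and an acidic quench limit migration of the lactone acyl group to O9.

Step 17
Reactants: 26 C9 alcohol; 27 isovaleryl chloride (3-methylbutanoyl chloride)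
Product: 28 C9 isovalerate with both silyl ethers and the benzyl ether in place
Conditions: 27, pyridine, DMAP (cat.), CH2Cl2, 0 → 20 °C
Reagents that add atoms: none
Why: DMAP-catalysed esterification of the equatorial secondary alcohol; no enolisable centre other than C11 is exposed.

Step 18
Reactants: 28 C9 isovalerate
Product: 29 diol (C2–OH and C3–OH free)
Conditions: HF·pyridine, pyridine, THF, 0 → 20 °C
Reagents that add atoms: none
Why: Fluoride-mediated cleavage of both primary silyl ethers under buffered, non-basic conditions that leave the lactone, the isovalerate and the benzyl ether untouched.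

Step 19
Reactants: 29 diol
Product: 30 dialdehyde (C2 and C3 as CHO)
Conditions: Dess–Martin periodinane, NaHCO3, CH2Cl2, 0 → 20 °C; used crude
Reagents that add atoms: none
Why: Dess–Martin oxidation of two primary alcohols under buffered conditions, mild enough for the α-stereocentre C4 and the β-alkoxy aldehydes; the product is taken on directly.

Step 20
Reactants: 30 dialdehyde
Product: 31 bicyclic alkene (11-oxabicyclo[4.4.1]undec-3-ene core, C2=C3; lactone, isovalerate and benzyl ether in place)
Conditions: TiCl3(DME)1.5, Zn–Cu couple, DME, reflux; slow addition of 30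
Reagents that add atoms: none
Why: McMurry coupling: low-valent titanium joins the two aldehydes to the pinacolate and deoxygenates it to the cis C2=C3 alkene, closing the carbocycle-side oxepane; aldehydes couple much faster than the esters present, and high dilution favours the intramolecular pathway. Only the 5R epimer with cis arms can close.

Step 21
Reactants: 31 bicyclic alkene
Product: 32 saturated hydroxymethyl lactone (C13–OH)
Conditions: H2 (1 atm), Pd/C, EtOAc, 20 °C
Reagents that add atoms: none
Why: Catalytic hydrogenation of the C2=C3 bond and hydrogenolysis of the benzyl ether in one operation; no stereocentre is created.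

Step 22
Reactants: 32 saturated hydroxymethyl lactone
Product: 34 CNP0274454.1 (target), via mesylate 33 (not isolated)
Conditions: MsCl, Et3N, CH2Cl2, 0 °C; then DBU, 20 °C
Reagents that add atoms: none
Why: Mesylation followed by E1cB elimination across C11–C13; the only acidic hydrogen β to the leaving group is H11, so the exocyclic methylene forms and the C11 stereocentre is erased.

## Compound list

1 | (S)-lactic acid | C[C@H](O)C(=O)O | starting material
2 | (2S,5S)-2-tert-butyl-5-methyl-1,3-dioxolan-4-one | C[C@@H]1O[C@H](C(C)(C)C)OC1=O | intermediate
3 | 2-(tert-butyldimethylsilyloxy)ethanol | CC(C)(C)[Si](C)(C)OCCO | starting material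
4 | 2-(tert-butyldimethylsilyloxy)ethyl trifluoromethanesulfonate | CC(C)(C)[Si](C)(C)OCCOS(=O)(=O)C(F)(F)F | intermediate
5 | (2S,5R)-2-tert-butyl-5-[2-(tert-butyldimethylsilyloxy)ethyl]-5-methyl-1,3-dioxolan-4-one | C[C@]1(CCO[Si](C)(C)C(C)(C)C)O[C@H](C(C)(C)C)OC1=O | intermediate
6 | (R)-4-(tert-butyldimethylsilyloxy)-2-hydroxy-2-methylbutanoic acid | C[C@@](O)(CCO[Si](C)(C)C(C)(C)C)C(=O)O | intermediate
7 | methyl (S)-3-hydroxy-2-methylpropanoate | COC(=O)[C@@H](C)CO | starting material
8 | methyl (S)-3-(tert-butyldimethylsilyloxy)-2-methylpropanoate | COC(=O)[C@@H](C)CO[Si](C)(C)C(C)(C)C | intermediate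
9 | (S)-3-(tert-butyldimethylsilyloxy)-N-methoxy-N,2-dimethylpropanamide | CON(C)C(=O)[C@@H](C)CO[Si](C)(C)C(C)(C)C | intermediate
10 | (S)-4-(tert-butyldimethylsilyloxy)-1-chloro-3-methylbutan-2-one | ClCC(=O)[C@@H](C)CO[Si](C)(C)C(C)(C)C | intermediate
11 | (3S)-4-(tert-butyldimethylsilyloxy)-3-methyl-2-oxobutyl (2R)-4-(tert-butyldimethylsilyloxy)-2-hydroxy-2-methylbutanoate | C[C@@](O)(CCO[Si](C)(C)C(C)(C)C)C(=O)OCC(=O)[C@@H](C)CO[Si](C)(C)C(C)(C)C | intermediate
12 | (2S,6R)-1,8-bis(tert-butyldimethylsilyloxy)-4,6-dihydroxy-2,6-dimethyloctane-3,5-dione (both C4 epimers; germacrane C8) | C[C@@](O)(CCO[Si](C)(C)C(C)(C)C)C(=O)C(O)C(=O)[C@@H](C)CO[Si](C)(C)C(C)(C)C | intermediate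
13 | (2R)-2-[2-(tert-butyldimethylsilyloxy)ethyl]-5-[(2S)-1-(tert-butyldimethylsilyloxy)propan-2-yl]-4-hydroxy-2-methylfuran-3(2H)-one | CC(C)(C)[Si](C)(C)OCC[C@@]1(C)OC([C@@H](C)CO[Si](C)(C)C(C)(C)C)=C(O)C1=O | intermediate
14 | but-3-enoic acid | C=CCC(=O)O | starting material
15 | (R)-4-benzyl-1,3-oxazolidin-2-one | O=C1N[C@H](Cc2ccccc2)CO1 | starting material
16 | but-3-enoic pivalic anhydride | C=CCC(=O)OC(=O)C(C)(C)C | intermediate
17 | (R)-4-benzyl-3-(but-3-enoyl)-1,3-oxazolidin-2-one | O=C1OC[C@@H](Cc2ccccc2)N1C(=O)CC=C | intermediate
18 | (R)-4-benzyl-3-[(2S)-2-(benzyloxymethyl)but-3-enoyl]-1,3-oxazolidin-2-one | O=C1OC[C@@H](Cc2ccccc2)N1C(=O)[C@H](COCc3ccccc3)C=C | intermediate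
19 | (S)-2-(benzyloxymethyl)but-3-eneperoxoic acid | OOC(=O)[C@H](COCc1ccccc1)C=C | intermediate
20 | (S)-2-(benzyloxymethyl)but-3-enoic acid | OC(=O)[C@H](COCc1ccccc1)C=C | intermediate
21 | (S)-2-(benzyloxymethyl)but-3-enoyl chloride | ClC(=O)[C@H](COCc1ccccc1)C=C | intermediate
22 | (5R)-5-[2-(tert-butyldimethylsilyloxy)ethyl]-2-[(2S)-1-(tert-butyldimethylsilyloxy)propan-2-yl]-5-methyl-4-oxo-4,5-dihydrofuran-3-yl (2S)-2-(benzyloxymethyl)but-3-enoate | CC(C)(C)[Si](C)(C)OCC[C@@]1(C)OC([C@@H](C)CO[Si](C)(C)C(C)(C)C)=C(OC(=O)[C@H](COCc2ccccc2)C=C)C1=O | intermediate
23 | tricyclic cyclobutane photoadduct (4S,5R,7R,8S,10R,11S) | CC(C)(C)[Si](C)(C)OCC[C@@]1(C)O[C@@]2([C@@H](C)CO[Si](C)(C)C(C)(C)C)C[C@@H]3[C@@H](COCc4ccccc4)C(=O)O[C@]23C1=O | intermediate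
24 | C8=C9 trimethylsilyl enol ether of the ring-expanded oxepane (4S,5R,7R,10R,11S) | CC(C)(C)[Si](C)(C)OCC[C@@]1(C)O[C@@H]([C@@H](C)CO[Si](C)(C)C(C)(C)C)C[C@@H]2[C@@H](COCc3ccccc3)C(=O)OC2=C1O[Si](C)(C)C | intermediate
25 | trans-lactone-fused oxepan-3-one (4S,5R,7R,8R,10R,11S) | CC(C)(C)[Si](C)(C)OCC[C@@]1(C)O[C@@H]([C@@H](C)CO[Si](C)(C)C(C)(C)C)C[C@@H]2[C@@H](COCc3ccccc3)C(=O)O[C@H]2C1=O | intermediate
26 | C9 alcohol (4S,5R,7R,8R,9S,10R,11S) | CC(C)(C)[Si](C)(C)OCC[C@@]1(C)O[C@@H]([C@@H](C)CO[Si](C)(C)C(C)(C)C)C[C@@H]2[C@@H](COCc3ccccc3)C(=O)O[C@H]2[C@@H]1O | intermediate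
27 | isovaleryl chloride (3-methylbutanoyl chloride) | CC(C)CC(=O)Cl | starting material
28 | C9 isovalerate, bis-silyl ether, benzyl ether (configuration as 26) | CC(C)(C)[Si](C)(C)OCC[C@@]1(C)O[C@@H]([C@@H](C)CO[Si](C)(C)C(C)(C)C)C[C@@H]2[C@@H](COCc3ccccc3)C(=O)O[C@H]2[C@@H]1OC(=O)CC(C)C | intermediate
29 | C2,C3-diol (configuration as 26) | OCC[C@@]1(C)O[C@@H]([C@@H](C)CO)C[C@@H]2[C@@H](COCc3ccccc3)C(=O)O[C@H]2[C@@H]1OC(=O)CC(C)C | intermediate
30 | C2,C3-dialdehyde (spatial arrangement as 26) | O=CC[C@@]1(C)O[C@@H]([C@@H](C)C=O)C[C@@H]2[C@@H](COCc3ccccc3)C(=O)O[C@H]2[C@@H]1OC(=O)CC(C)C | intermediate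
31 | bicyclic C2=C3 alkene with C13 benzyl ether (4S,5R,7R,8R,9S,10R,11S) | c1ccccc1COC[C@H]2C(=O)O[C@@H]3[C@@H]2C[C@H]2O[C@](C)(CC=C[C@@H]2C)[C@H]3OC(=O)CC(C)C | intermediate
32 | saturated C13 alcohol (11,13-dihydro-13-hydroxy target; 11S) | OC[C@H]1C(=O)O[C@@H]2[C@@H]1C[C@H]1O[C@](C)(CCC[C@@H]1C)[C@H]2OC(=O)CC(C)C | intermediate
33 | C13 mesylate of 32 | CS(=O)(=O)OC[C@H]1C(=O)O[C@@H]2[C@@H]1C[C@H]1O[C@](C)(CCC[C@@H]1C)[C@H]2OC(=O)CC(C)C | intermediate
34 | CNP0274454.1 (4S,5R,7R,8R,9S,10R) | C=C1C(=O)O[C@@H]2[C@@H]1C[C@H]1O[C@](C)(CCC[C@@H]1C)[C@H]2OC(=O)CC(C)C | target

## Step count and least certain steps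

Total: 22 steps. Longest linear sequence: 15 steps (steps 1, 3, 4, 8, 9 and 13–22).

**Step 14 (key step, proposed new method).**
- What may go wrong: the ester may rest in its extended rotamer, so cyclisation could be slow and a photo-Fries-type acyl shift or dimerisation could take over. Facial selectivity may erode, because C11 must override the opposing preference of C10, and any epimerisation at C11 before irradiation translates directly into the wrong C7.
- Fallback (known chemistry: intramolecular [2+2] photocycloaddition of 2-alkenyloxy enones through an ether tether, then oxidation of the cyclic ether to the lactone), setting out from 13 and 18 and returning at 23. LiBH4 reduction of 18 should give (R)-2-(benzyloxymethyl)but-3-en-1-ol F1 and return 15. Mitsunobu O-alkylation of 13 with F1 (PPh3, DIAD) should give the 4-(alkenyloxy)furanone F2, whose C11 is no longer α to a carbonyl and whose tether has no rotamer penalty. Irradiation should give the tetrahydrofuran-fused photoadduct F3 with the same sense of induction. RuCl3/NaIO4 should oxidise C12 to the lactone carbonyl and, at the same time, the benzyl ether to the benzoate, giving the lactone benzoate F4. K2CO3/MeOH should remove the benzoyl group to the hydroxymethyl lactone F5, and neutral benzylation (2-benzyloxy-1-methylpyridinium triflate, MgO) returns to 23.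

**Step 15 (proposed new method).**
- What may go wrong: ionisation of the C5–C8 bond may fail or be slow, because that bond lies nearly in the plane of the C9 carbonyl. The silyl ether oxygen may capture the cation irreversibly, C4 may scramble through loss of a proton from the oxocarbenium ion, and hydride may add to the wrong face, which would leave material unable to close in step 20.
- Fallback (known chemistry in two separate operations), setting out from 23 and returning at 25. Brønsted-acid hydrolytic opening of the alkoxycyclobutyl ketone (PPTS, wet MeCN, 40 °C), the classical de Mayo-type retro-aldol outcome, should give the open-chain hydroxy diketone F6 after collapse of the hemiketal. Established reductive cycloetherification between the C10 hydroxyl and the C5 ketone (Et3SiH, TMSOTf, MeCN, −40 °C), followed by the same DBU treatment, closes the oxepane to 25.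

**Step 9.**
- What may go wrong: enolate formation may be diverted by the free tertiary alkoxide (hemiketal formation with the ketone), the hydroxy diketone may undergo retro-Claisen cleavage before cyclisation, and partial enolisation towards C4 would erode that centre.
- Fallback (Claisen condensation and later oxidation at C8), setting out from 9 and 5 and returning at 13. MeMgBr converts 9 into the methyl ketone F7. Its kinetic lithium enolate (LDA, −78 °C) is acylated by 5 with loss of pivalaldehyde, and acidic work-up closes the 4-unsubstituted furanone F8 (cyclodehydration of an α′-hydroxy 1,3-diketone). Epoxidation of the C5=C8 bond with dimethyldioxirane and acid-induced opening of the epoxide, as practised on chromones and flavones, then gives 13.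

**Step 20.**
- What may go wrong: the bridged ring may fail to close, so that intermolecular coupling or arrest at the pinacol stage takes over, and the hot Lewis-acidic medium may cause β-elimination of the ring oxygen or epimerisation at C4 in 30.
- Fallback (metathesis in place of reductive coupling), setting out from 30 and returning at 31. Double Wittig methylenation (Ph3P=CH2, THF, −78 → 0 °C) should give the diene F9, and ring-closing metathesis with the second-generation Grubbs catalyst in dilute CH2Cl2 at reflux should close the C2=C3 bond to 31 with loss of ethylene.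

**Step 16.**
- What may go wrong: hydride may be delivered from the methyl face if the oxepanone prefers another conformer, and the C9 alkoxide may take over the lactone acyl group.
- Fallback (inversion in place of facial control), setting out from 25 and returning at 28. If reduction gives mainly the C9 epimer F10, esterification with inversion under Mitsunobu conditions (isovaleric acid, PPh3, DIAD) should give 28 directly.

## Further compounds

F1 | step 14 | (R)-2-(benzyloxymethyl)but-3-en-1-ol | OC[C@H](COCc1ccccc1)C=C
F2 | step 14 | (2R)-4-{[(2S)-2-(benzyloxymethyl)but-3-en-1-yl]oxy}-2-[2-(tert-butyldimethylsilyloxy)ethyl]-5-[(2S)-1-(tert-butyldimethylsilyloxy)propan-2-yl]-2-methylfuran-3(2H)-one | CC(C)(C)[Si](C)(C)OCC[C@@]1(C)OC([C@@H](C)CO[Si](C)(C)C(C)(C)C)=C(OC[C@H](COCc2ccccc2)C=C)C1=O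
F3 | step 14 | tetrahydrofuran-fused photoadduct (C12 as CH2, otherwise as 23) | CC(C)(C)[Si](C)(C)OCC[C@@]1(C)O[C@@]2([C@@H](C)CO[Si](C)(C)C(C)(C)C)C[C@@H]3[C@@H](COCc4ccccc4)CO[C@]23C1=O
F4 | step 14 | photoadduct lactone with C13 benzoate | CC(C)(C)[Si](C)(C)OCC[C@@]1(C)O[C@@]2([C@@H](C)CO[Si](C)(C)C(C)(C)C)C[C@@H]3[C@@H](COC(=O)c4ccccc4)C(=O)O[C@]23C1=O
F5 | step 14 | photoadduct lactone with free C13 hydroxyl | CC(C)(C)[Si](C)(C)OCC[C@@]1(C)O[C@@]2([C@@H](C)CO[Si](C)(C)C(C)(C)C)C[C@@H]3[C@@H](CO)C(=O)O[C@]23C1=O
F6 | step 15 | open-chain hydroxy diketone (C5 ketone, C9 ketone, C10 tertiary alcohol, trans-substituted lactone) | CC(C)(C)[Si](C)(C)OCC[C@@](C)(O)C(=O)[C@@H]1OC(=O)[C@H](COCc2ccccc2)[C@H]1CC(=O)[C@@H](C)CO[Si](C)(C)C(C)(C)C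
F7 | step 9 | (S)-4-(tert-butyldimethylsilyloxy)-3-methylbutan-2-one | CC(=O)[C@@H](C)CO[Si](C)(C)C(C)(C)C
F8 | step 9 | (2R)-2-[2-(tert-butyldimethylsilyloxy)ethyl]-5-[(2S)-1-(tert-butyldimethylsilyloxy)propan-2-yl]-2-methylfuran-3(2H)-one | CC(C)(C)[Si](C)(C)OCC[C@@]1(C)OC([C@@H](C)CO[Si](C)(C)C(C)(C)C)=CC1=O
F9 | step 20 | diene (C2 and C3 as vinyl termini, otherwise as 30) | C=CC[C@@]1(C)O[C@@H]([C@@H](C)C=C)C[C@@H]2[C@@H](COCc3ccccc3)C(=O)O[C@H]2[C@@H]1OC(=O)CC(C)C
F10 | step 16 | C9 epimer of 26 | CC(C)(C)[Si](C)(C)OCC[C@@]1(C)O[C@@H]([C@@H](C)CO[Si](C)(C)C(C)(C)C)C[C@@H]2[C@@H](COCc3ccccc3)C(=O)O[C@H]2[C@H]1O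
A1 | alternative 1 | C5-iodomethyl oxepane with C9 isovalerate, C8 triethylsilyl ether and (Z)-2-(ethylsulfonylmethyl)enoate | IC[C@H]1O[C@](C)(CCC[C@@H]1C)[C@@H](OC(=O)CC(C)C)[C@H](O[Si](CC)(CC)CC)/C=C(\CS(=O)(=O)CC)C(=O)OC
A2 | alternative 1 | bicyclic α-methylene ester with C8 triethylsilyl ether | COC(=O)C(=C)[C@H]1C[C@H]2O[C@](C)(CCC[C@@H]2C)[C@@H](OC(=O)CC(C)C)[C@@H]1O[Si](CC)(CC)CC
A3 | alternative 2 | lactone diazo ketone with 3-methyl-2-vinyloxetane | CC(=[N+]=[N-])C(=O)[C@@H]1OC(=O)C[C@H]1C[C@H]1O[C@@H](C=C)[C@@H]1C
A4 | alternative 2 | bicyclic lactone with C9 ketone and C2=C3 alkene | C1C(=O)O[C@@H]2[C@@H]1C[C@H]1O[C@](C)(CC=C[C@@H]1C)C2=O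
A5 | alternative 3 | oxepane aldehyde with C9 silyl ether and (Z)-2-(bromomethyl)enoate | COC(=O)/C(CBr)=C/C[C@H]1O[C@](C)(CCC[C@@H]1C)[C@@H](O[Si](C)(C)C(C)(C)C)C=O
A6 | alternative 3 | C9 tert-butyldimethylsilyl ether of the deacylated target | C=C1C(=O)O[C@@H]2[C@@H]1C[C@H]1O[C@](C)(CCC[C@@H]1C)[C@H]2O[Si](C)(C)C(C)(C)C
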